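The route rests on disconnecting ring C at the O1–C8a aryl ether bond. C8a of ring A sits next to C4a, which carries the C4 ketone. A fluorine on C8a is therefore switched on for substitution by that carbonyl and, as the only leaving group on a fully substituted ring A, fixes where the pyranone oxygen is attached, so no step has to differentiate the oxygens at C5, C7 and C8a. In one operation the C2 alkoxide of an open-chain anti aldol displaces this fluoride and closes the chroman-4-one with both stereocentres already in place. The precursor is a hexasubstituted 2-fluoroaryl ketone with a (2R,3R)-configured β-hydroxy-α-(methoxymethoxy) side chain.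

Key step: step 12

Assumption: the magnesium-chelated Z-enolate of glycolyl imide 20 is taken to show the same facial and anti preference as the corresponding propionyl imides, which from the (S)-auxiliary leads to the (2R,3R) adduct; were the sense reversed, the (R)-auxiliary would serve.

Step 1
Reactants: 1 5-fluororesorcinol
Product: 2 1-fluoro-3,5-bis(methoxymethoxy)benzene
Conditions: MOMCl (2.5 equiv), i-Pr2NEt (3 equiv), CH2Cl2, 0 °C → rt
Reagents that add atoms: chloromethyl methyl ether, COCCl
Why: Base-mediated O-alkylation (Williamson type) of both phenols gives acetals that later act as ortho-directing groups and are removed only in the last step.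

Step 2
Reactants: 2 1-fluoro-3,5-bis(methoxymethoxy)benzene; 3 prenyl bromide
Product: 5 5-fluoro-1,3-bis(methoxymethoxy)-2-(3-methylbut-2-en-1-yl)benzene, via C2-aryllithium 4 (not isolated)
Conditions: n-BuLi (1.05 equiv), THF, −78 → −20 °C; CuI (10 mol %), 3, −78 °C → rt
Reagents that add atoms: none
Why: Directed ortho-metalation, in which butyllithium held by the two flanking OMOM oxygens removes the C2 proton (coordination control, preferred over the single-oxygen sites next to fluorine), followed by SN2 alkylation at the primary carbon of prenyl bromide with copper(I) suppressing SN2′ attack.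

Step 3
Reactants: 5 5-fluoro-1,3-bis(methoxymethoxy)-2-(3-methylbut-2-en-1-yl)benzene
Product: 7 1-fluoro-2-iodo-3,5-bis(methoxymethoxy)-4-(3-methylbut-2-en-1-yl)benzene, via C4-aryllithium 6 (not isolated)
Conditions: s-BuLi (1.1 equiv), THF, −78 °C; I2, −78 °C
Reagents that add atoms: iodine, II
Why: A second directed ortho-metalation at one of the two symmetry-equivalent C–H positions flanked by F and OMOM, kept at −78 °C so that the ortho-fluoro aryllithium does not lose LiF, followed by iodinolysis.

Step 4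
Reactants: 8 (R)-lavandulol
Product: 9 (R)-lavandulyl iodide
Conditions: I2, PPh3, imidazole, CH2Cl2, 0 °C → rt
Reagents that add atoms: iodine, II
Why: Appel-type iodination, an SN2 displacement of the alkoxyphosphonium ion at the primary carbon that leaves the adjacent stereocentre untouched.

Step 5
Reactants: 9 (R)-lavandulyl iodide; 7 1-fluoro-2-iodo-3,5-bis(methoxymethoxy)-4-(3-methylbut-2-en-1-yl)benzene
Product: 12 1-fluoro-3,5-bis(methoxymethoxy)-4-(3-methylbut-2-en-1-yl)-2-[(2S)-5-methyl-2-(prop-1-en-2-yl)hex-4-en-1-yl]benzene, via lavandulyllithium 10 (not isolated), via lavandulylzinc chloride 11 (not isolated)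
Conditions: 9 (1.3 equiv), t-BuLi (2.05 equiv per 9), Et2O, −78 °C; ZnCl2 (THF), −78 °C → rt; 7, Pd(OAc)2 (3 mol %), SPhos (6 mol %), THF, 40 °C
Reagents that add atoms: none
Why: Iodine–lithium exchange, transmetalation to zinc and Negishi sp3–sp2 coupling, in which the bulky biarylphosphine makes reductive elimination at the di-ortho-substituted aryl–palladium faster than β-hydride elimination; the stereocentre β to the metal is not involved and is only renamed S by the CIP priority change.

Step 6
Reactants: 13 2,4-dihydroxybenzaldehyde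
Product: 14 2,4-bis(methoxymethoxy)benzaldehyde
Conditions: MOMCl (3 equiv), i-Pr2NEt (4 equiv), CH2Cl2, 0 → 40 °C
Reagents that add atoms: chloromethyl methyl ether, COCCl
Why: O-Alkylation of both phenols (the hydrogen-bonded 2-OH needs excess reagent and gentle warming) gives an aldehyde without acidic protons for the aldol step.

Step 7
Reactants: 15 methyl glycolate
Product: 16 methyl 2-(methoxymethoxy)acetate
Conditions: MOMCl (1.3 equiv), i-Pr2NEt (1.5 equiv), CH2Cl2, 0 °C → rt
Reagents that add atoms: chloromethyl methyl ether, COCCl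
Why: O-Alkylation of the hydroxyl installs at the outset the acetal that will cap the future C3 oxygen, a group that cannot migrate to a neighbouring alkoxide.

Step 8
Reactants: 16 methyl 2-(methoxymethoxy)acetate; 17 (S)-4-benzyloxazolidin-2-one
Product: 20 (S)-4-benzyl-3-[2-(methoxymethoxy)acetyl]oxazolidin-2-one, via potassium carboxylate 18 (not isolated), via pivalic mixed anhydride 19 (not isolated)
Conditions: KOSiMe3 (1.0 equiv), THF, rt; PivCl (1.0 equiv), −20 °C; 17, LiCl, Et3N, −20 °C → rt
Reagents that add atoms: none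
Why: Anhydrous ester cleavage by silanolate, conversion of the carboxylate into the pivalic mixed anhydride and LiCl/Et3N-mediated N-acylation of the oxazolidinone at the less hindered carbonyl (mixed-anhydride imide synthesis).

Step 9
Reactants: 20 (S)-4-benzyl-3-[2-(methoxymethoxy)acetyl]oxazolidin-2-one; 14 2,4-bis(methoxymethoxy)benzaldehyde
Product: 22 (S)-4-benzyl-3-[(2R,3R)-3-[2,4-bis(methoxymethoxy)phenyl]-3-hydroxy-2-(methoxymethoxy)propanoyl]oxazolidin-2-one, via O-trimethylsilyl aldol ether 21 (not isolated)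
Conditions: MgCl2 (20 mol %), Et3N (2 equiv), TMSCl (1.5 equiv), EtOAc, rt; then HF·pyridine, pyridine, THF, 0 °C
Reagents that add atoms: none
Why: Magnesium-halide-catalysed direct anti-aldol of an N-acyloxazolidinone with a non-enolisable aromatic aldehyde, in which the chelated Z-magnesium enolate is attacked on the face away from the benzyl group (sets the α-carbon, the future C3, as R) through a boat transition state (anti, sets the carbinol, the future C2, as R), O-silylation of the aldolate turns the metal over and blocks retro-aldol, and buffered HF then frees the hydroxyl without protic acid.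

Step 10
Reactants: 22 (S)-4-benzyl-3-[(2R,3R)-3-[2,4-bis(methoxymethoxy)phenyl]-3-hydroxy-2-(methoxymethoxy)propanoyl]oxazolidin-2-one
Product: 23 (2R,3R)-3-[2,4-bis(methoxymethoxy)phenyl]-3-hydroxy-N-methoxy-2-(methoxymethoxy)-N-methylpropanamide
Conditions: MeNHOMe·HCl (3 equiv), AlMe3 (3 equiv), CH2Cl2, −20 → 0 °C; Rochelle salt work-up
Reagents that add atoms: N,O-dimethylhydroxylamine hydrochloride, CNOC.Cl
Why: Weinreb transamidation, in which the aluminium amide, anchored by the free β-hydroxyl as its aluminium alkoxide, attacks the exocyclic imide carbonyl and releases the auxiliary without touching either stereocentre.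

Step 11
Reactants: 12 1-fluoro-3,5-bis(methoxymethoxy)-4-(3-methylbut-2-en-1-yl)-2-[(2S)-5-methyl-2-(prop-1-en-2-yl)hex-4-en-1-yl]benzene; 23 (2R,3R)-3-[2,4-bis(methoxymethoxy)phenyl]-3-hydroxy-N-methoxy-2-(methoxymethoxy)-N-methylpropanamide
Product: 27 (2R,3R)-3-[2,4-bis(methoxymethoxy)phenyl]-1-{2-fluoro-4,6-bis(methoxymethoxy)-5-(3-methylbut-2-en-1-yl)-3-[(2S)-5-methyl-2-(prop-1-en-2-yl)hex-4-en-1-yl]phenyl}-3-hydroxy-2-(methoxymethoxy)propan-1-one, via C4a-aryllithium 24 (not isolated), via lithium alkoxide 25 (not isolated), via tetrahedral adduct 26 (not isolated)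
Conditions: 12 (2.2 equiv, the excess is returned as 12), s-BuLi (2.1 equiv), THF, −78 °C; 23 (1.0 equiv), −78 °C; AcOH, −78 °C → rt
Reagents that add atoms: none
Why: Directed ortho-metalation at the last ring C–H (between F and OMOM) followed by Weinreb ketone synthesis, in which the first equivalent of aryllithium turns the hydroxyl into a lithium alkoxide that shields the α-C–H and cannot be eliminated, and the second adds to the amide to give a chelated tetrahedral adduct that releases the ketone only on cold acidic quench, so neither over-addition nor alkoxide–ketone contact occurs.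

Step 12
Reactants: 27 (2R,3R)-3-[2,4-bis(methoxymethoxy)phenyl]-1-{2-fluoro-4,6-bis(methoxymethoxy)-5-(3-methylbut-2-en-1-yl)-3-[(2S)-5-methyl-2-(prop-1-en-2-yl)hex-4-en-1-yl]phenyl}-3-hydroxy-2-(methoxymethoxy)propan-1-one
Product: 29 (2R,3R)-2-[2,4-bis(methoxymethoxy)phenyl]-3,5,7-tris(methoxymethoxy)-6-(3-methylbut-2-en-1-yl)-8-[(2S)-5-methyl-2-(prop-1-en-2-yl)hex-4-en-1-yl]chroman-4-one, via potassium alkoxide 28 (not isolated)
Conditions: KHMDS (1.0 equiv), 18-crown-6 (1.0 equiv), THF, −78 → 0 °C; pH 7 buffer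
Reagents that add atoms: none
Why: KHMDS removes the C2–OH proton and the potassium alkoxide 28 adds to C8a ipso to fluorine; the anionic σ-adduct is stabilised by the ortho C4 carbonyl and collapses with loss of fluoride (addition–elimination SNAr). The closest known reaction type is the base-mediated cyclisation of β-hydroxy 2-fluoroaryl ketones to chroman-4-ones. Ring C closes in a 6-exo-trig mode, O1 attacking an sp2 carbon whose leaving group and delocalised charge lie outside the new ring. No stereocentre is formed: the C2–O, C2–H, C3–O and C3–H bonds stay intact, so the anti pair fixed in step 9 reappears as the 2,3-trans ring. The step needs chemoselectivity for ring closure over retro-aldol cleavage, C3 enolisation and base-induced opening of the product; this should be secured by ortho-acyl activation of the only C–F bond, by a non-migrating C3 acetal that rules out five-ring closure, and by exactly one equivalent of a hindered amide base at low temperature (cyclisation is enthalpy-controlled, fragmentation entropy-favoured, and no base remains once KF has formed).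

Step 13
Reactants: 29 (2R,3R)-2-[2,4-bis(methoxymethoxy)phenyl]-3,5,7-tris(methoxymethoxy)-6-(3-methylbut-2-en-1-yl)-8-[(2S)-5-methyl-2-(prop-1-en-2-yl)hex-4-en-1-yl]chroman-4-one
Product: 30 (2R,3R)-2-(2,4-dihydroxyphenyl)-3,5,7-trihydroxy-6-(3-methylbut-2-en-1-yl)-8-[(2S)-5-methyl-2-(prop-1-en-2-yl)hex-4-en-1-yl]-2,3-dihydro-4H-chromen-4-one
Conditions: 3 M aq HCl–MeOH (1:5), 45 °C
Reagents that add atoms: none
Why: Acid-catalysed solvolysis of the five MOM acetals, in which oxocarbenium formation should be much faster than protonation of the side-chain alkenes at this acidity, while the 2,3-trans arrangement is the thermodynamically preferred one and so survives.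

Compound list
1 | 5-fluororesorcinol (5-fluorobenzene-1,3-diol) | Oc1cc(O)cc(F)c1 | starting material
2 | 1-fluoro-3,5-bis(methoxymethoxy)benzene | COCOc1cc(F)cc(OCOC)c1 | intermediate
3 | prenyl bromide (1-bromo-3-methylbut-2-ene) | CC(C)=CCBr | starting material
4 | [4-fluoro-2,6-bis(methoxymethoxy)phenyl]lithium (not isolated) | [Li]c1c(OCOC)cc(F)cc1OCOC | intermediate
5 | 5-fluoro-1,3-bis(methoxymethoxy)-2-(3-methylbut-2-en-1-yl)benzene | CC(C)=CCc1c(OCOC)cc(F)cc1OCOC | intermediate
6 | [2-fluoro-4,6-bis(methoxymethoxy)-5-(3-methylbut-2-en-1-yl)phenyl]lithium (not isolated) | CC(C)=CCc1c(OCOC)c([Li])c(F)cc1OCOC | intermediate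
7 | 1-fluoro-2-iodo-3,5-bis(methoxymethoxy)-4-(3-methylbut-2-en-1-yl)benzene | CC(C)=CCc1c(OCOC)c(I)c(F)cc1OCOC | intermediate
8 | (R)-lavandulol, (2R)-5-methyl-2-(prop-1-en-2-yl)hex-4-en-1-ol | C=C(C)[C@@H](CC=C(C)C)CO | starting material
9 | (R)-lavandulyl iodide, (5R)-6-iodo-2-methyl-5-(prop-1-en-2-yl)hex-2-ene | C=C(C)[C@@H](CC=C(C)C)CI | intermediate
10 | lavandulyllithium, stereocentre as in 9 (not isolated) | C=C(C)[C@@H](CC=C(C)C)C[Li] | intermediate
11 | lavandulylzinc chloride, stereocentre as in 9 (not isolated) | C=C(C)[C@@H](CC=C(C)C)C[Zn]Cl | intermediate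
12 | 1-fluoro-3,5-bis(methoxymethoxy)-4-(3-methylbut-2-en-1-yl)-2-[(2S)-5-methyl-2-(prop-1-en-2-yl)hex-4-en-1-yl]benzene | C=C(C)[C@@H](CC=C(C)C)Cc1c(F)cc(OCOC)c(CC=C(C)C)c1OCOC | intermediate
13 | 2,4-dihydroxybenzaldehyde | O=Cc1ccc(O)cc1O | starting material
14 | 2,4-bis(methoxymethoxy)benzaldehyde | O=Cc1ccc(OCOC)cc1OCOC | intermediate
15 | methyl glycolate (methyl 2-hydroxyacetate) | COC(=O)CO | starting material
16 | methyl 2-(methoxymethoxy)acetate | COCOCC(=O)OC | intermediate
17 | (S)-4-benzyloxazolidin-2-one | O=C1N[C@@H](Cc2ccccc2)CO1 | starting material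
18 | potassium 2-(methoxymethoxy)acetate (not isolated) | COCOCC(=O)[O-].[K+] | intermediate
19 | 2-(methoxymethoxy)acetic pivalic anhydride (not isolated) | COCOCC(=O)OC(=O)C(C)(C)C | intermediate
20 | (S)-4-benzyl-3-[2-(methoxymethoxy)acetyl]oxazolidin-2-one | COCOCC(=O)N1C(=O)OC[C@@H]1Cc1ccccc1 | intermediate
21 | (S)-4-benzyl-3-[(2R,3R)-3-[2,4-bis(methoxymethoxy)phenyl]-2-(methoxymethoxy)-3-(trimethylsilyloxy)propanoyl]oxazolidin-2-one (not isolated) | O=C([C@H](OCOC)[C@H](O[Si](C)(C)C)c1ccc(OCOC)cc1OCOC)N1C(=O)OC[C@@H]1Cc1ccccc1 | intermediate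
22 | (S)-4-benzyl-3-[(2R,3R)-3-[2,4-bis(methoxymethoxy)phenyl]-3-hydroxy-2-(methoxymethoxy)propanoyl]oxazolidin-2-one | O=C([C@H](OCOC)[C@H](O)c1ccc(OCOC)cc1OCOC)N1C(=O)OC[C@@H]1Cc1ccccc1 | intermediate
23 | (2R,3R)-3-[2,4-bis(methoxymethoxy)phenyl]-3-hydroxy-N-methoxy-2-(methoxymethoxy)-N-methylpropanamide | CON(C)C(=O)[C@H](OCOC)[C@H](O)c1ccc(OCOC)cc1OCOC | intermediate
24 | {2-fluoro-4,6-bis(methoxymethoxy)-5-(3-methylbut-2-en-1-yl)-3-[(2S)-5-methyl-2-(prop-1-en-2-yl)hex-4-en-1-yl]phenyl}lithium (not isolated) | C=C(C)[C@@H](CC=C(C)C)Cc1c(F)c([Li])c(OCOC)c(CC=C(C)C)c1OCOC | intermediate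
25 | lithium alkoxide of 23 (not isolated) | CON(C)C(=O)[C@H](OCOC)[C@H](O[Li])c1ccc(OCOC)cc1OCOC | intermediate
26 | dilithiated tetrahedral adduct of 24 and 25, aminal carbon of undefined configuration (not isolated) | C=C(C)[C@@H](CC=C(C)C)Cc1c(OCOC)c(CC=C(C)C)c(OCOC)c(C(O[Li])(N(C)OC)[C@H](OCOC)[C@H](O[Li])c2ccc(OCOC)cc2OCOC)c1F | intermediate
27 | (2R,3R)-3-[2,4-bis(methoxymethoxy)phenyl]-1-{2-fluoro-4,6-bis(methoxymethoxy)-5-(3-methylbut-2-en-1-yl)-3-[(2S)-5-methyl-2-(prop-1-en-2-yl)hex-4-en-1-yl]phenyl}-3-hydroxy-2-(methoxymethoxy)propan-1-one (key-step precursor) | C=C(C)[C@@H](CC=C(C)C)Cc1c(OCOC)c(CC=C(C)C)c(OCOC)c(C(=O)[C@H](OCOC)[C@H](O)c2ccc(OCOC)cc2OCOC)c1F | intermediate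
28 | potassium alkoxide of 27 (not isolated) | C=C(C)[C@@H](CC=C(C)C)Cc1c(OCOC)c(CC=C(C)C)c(OCOC)c(C(=O)[C@H](OCOC)[C@H]([O-])c2ccc(OCOC)cc2OCOC)c1F.[K+] | intermediate
29 | (2R,3R)-2-[2,4-bis(methoxymethoxy)phenyl]-3,5,7-tris(methoxymethoxy)-6-(3-methylbut-2-en-1-yl)-8-[(2S)-5-methyl-2-(prop-1-en-2-yl)hex-4-en-1-yl]chroman-4-one (key-step product) | C=C(C)[C@@H](CC=C(C)C)Cc1c(OCOC)c(CC=C(C)C)c(OCOC)c2c1O[C@H](c1ccc(OCOC)cc1OCOC)[C@@H](OCOC)C2=O | intermediate
30 | (2R,3R)-2-(2,4-dihydroxyphenyl)-3,5,7-trihydroxy-6-(3-methylbut-2-en-1-yl)-8-[(2S)-5-methyl-2-(prop-1-en-2-yl)hex-4-en-1-yl]-2,3-dihydro-4H-chromen-4-one | C=C(C)[C@@H](CC=C(C)C)Cc1c(O)c(CC=C(C)C)c(O)c2c1O[C@H](c1ccc(O)cc1O)[C@@H](O)C2=O | target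

Total step count: 13. Longest linear sequence: 7 steps (steps 7–13 from methyl glycolate; equally steps 1, 2, 3, 5, 11, 12, 13 from 5-fluororesorcinol).

Steps most likely to fail

1. Step 12. The potassium β-alkoxide ketone may fragment by retro-aldol, or enolise at C3, faster than it closes onto a ring carbon whose activating carbonyl is twisted and flanked by donors; base left over could also open or epimerise the product. Fallback: setting out from 27, the hydroxyl is silylated under neutral conditions (N,O-bis(trimethylsilyl)acetamide, CH2Cl2, rt) to the C2-O-trimethylsilyl ether F1. F1 is then exposed to a substoichiometric anhydrous fluoride source (tetrabutylammonium difluorotriphenylsilicate, 10–20 mol %, THF–DMF, 0 °C → rt). Fluoride unmasks the alkoxide at silicon, the alkoxide closes onto C8a, and the fluoride expelled there cleaves the next silyl ether. The nucleophile is thus generated by Si–F bond formation in a chain and not by stoichiometric deprotonation, so the free aldolate is only a fleeting chain carrier and no base is present at the end. This fluoride-relayed desilylative SNAr returns to the route at 29.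

2. Step 9. The α-alkoxy oxygen may compete for magnesium and lower or reverse the anti and facial selectivity, and addition to the electron-rich aldehyde may be slow enough for retro-aldol to erode the ratio before silylation. Fallback: setting out from 20 and 14, the dibutylboron enolate (Bu2BOTf, Et3N, CH2Cl2, −78 → 0 °C) should give the syn aldol adduct F2 with (2S,3R) configuration, in which the carbinol centre destined to become C2 is already R. Transamidation as in step 10 gives the syn Weinreb amide F3, union with 24 as in step 11 gives the syn hydroxy ketone F4, and ring closure as in step 12 gives the 2,3-cis penta-MOM chromanone F5. Brief treatment of F5 with DBU (CH2Cl2, rt) epimerises C3 through the C4 enolate to the diequatorial trans isomer, where the fallback rejoins the route at 29. The C3 configuration is thus set by thermodynamic equilibration of the closed ring and not by the aldol.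

3. Step 11. The hindered aryllithium may act as a base towards the α-C–H of the anionic, α-branched amide, or lose LiF to an aryne, before it adds to the carbonyl. Fallback: setting out from 23, silylation (TESCl, imidazole, DMF) gives the triethylsilyl ether F6 and reduction (DIBAL-H, THF, −78 °C) gives the aldehyde F7. Addition of 24 (generated from 12 as in step 11, 1.1 equiv, THF, −78 °C) to this far more electrophilic carbonyl gives the carbinol F8 as an epimer mixture at the new centre, which is of no consequence. Dess–Martin oxidation gives the silyl-protected ketone F9, and HF·pyridine (pyridine, THF, 0 °C) removes the silyl group, returning to the route at 27.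

Further compounds
F1 | step 12 | (2R,3R)-3-[2,4-bis(methoxymethoxy)phenyl]-1-{2-fluoro-4,6-bis(methoxymethoxy)-5-(3-methylbut-2-en-1-yl)-3-[(2S)-5-methyl-2-(prop-1-en-2-yl)hex-4-en-1-yl]phenyl}-2-(methoxymethoxy)-3-(trimethylsilyloxy)propan-1-one | C=C(C)[C@@H](CC=C(C)C)Cc1c(OCOC)c(CC=C(C)C)c(OCOC)c(C(=O)[C@H](OCOC)[C@H](O[Si](C)(C)C)c2ccc(OCOC)cc2OCOC)c1F
F2 | step 9 | (S)-4-benzyl-3-[(2S,3R)-3-[2,4-bis(methoxymethoxy)phenyl]-3-hydroxy-2-(methoxymethoxy)propanoyl]oxazolidin-2-one | O=C([C@@H](OCOC)[C@H](O)c1ccc(OCOC)cc1OCOC)N1C(=O)OC[C@@H]1Cc1ccccc1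
F3 | step 9 | (2S,3R)-3-[2,4-bis(methoxymethoxy)phenyl]-3-hydroxy-N-methoxy-2-(methoxymethoxy)-N-methylpropanamide | CON(C)C(=O)[C@@H](OCOC)[C@H](O)c1ccc(OCOC)cc1OCOC
F4 | step 9 | (2S,3R)-3-[2,4-bis(methoxymethoxy)phenyl]-1-{2-fluoro-4,6-bis(methoxymethoxy)-5-(3-methylbut-2-en-1-yl)-3-[(2S)-5-methyl-2-(prop-1-en-2-yl)hex-4-en-1-yl]phenyl}-3-hydroxy-2-(methoxymethoxy)propan-1-one | C=C(C)[C@@H](CC=C(C)C)Cc1c(OCOC)c(CC=C(C)C)c(OCOC)c(C(=O)[C@@H](OCOC)[C@H](O)c2ccc(OCOC)cc2OCOC)c1F
F5 | step 9 | (2R,3S)-2-[2,4-bis(methoxymethoxy)phenyl]-3,5,7-tris(methoxymethoxy)-6-(3-methylbut-2-en-1-yl)-8-[(2S)-5-methyl-2-(prop-1-en-2-yl)hex-4-en-1-yl]chroman-4-one | C=C(C)[C@@H](CC=C(C)C)Cc1c(OCOC)c(CC=C(C)C)c(OCOC)c2c1O[C@H](c1ccc(OCOC)cc1OCOC)[C@H](OCOC)C2=O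
F6 | step 11 | (2R,3R)-3-[2,4-bis(methoxymethoxy)phenyl]-N-methoxy-2-(methoxymethoxy)-N-methyl-3-(triethylsilyloxy)propanamide | CON(C)C(=O)[C@H](OCOC)[C@H](O[Si](CC)(CC)CC)c1ccc(OCOC)cc1OCOC
F7 | step 11 | (2R,3R)-3-[2,4-bis(methoxymethoxy)phenyl]-2-(methoxymethoxy)-3-(triethylsilyloxy)propanal | O=C[C@H](OCOC)[C@H](O[Si](CC)(CC)CC)c1ccc(OCOC)cc1OCOC
F8 | step 11 | (2S,3R)-3-[2,4-bis(methoxymethoxy)phenyl]-1-{2-fluoro-4,6-bis(methoxymethoxy)-5-(3-methylbut-2-en-1-yl)-3-[(2S)-5-methyl-2-(prop-1-en-2-yl)hex-4-en-1-yl]phenyl}-2-(methoxymethoxy)-3-(triethylsilyloxy)propan-1-ol, mixture of C1 epimers | C=C(C)[C@@H](CC=C(C)C)Cc1c(OCOC)c(CC=C(C)C)c(OCOC)c(C(O)[C@H](OCOC)[C@H](O[Si](CC)(CC)CC)c2ccc(OCOC)cc2OCOC)c1F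
F9 | step 11 | (2R,3R)-3-[2,4-bis(methoxymethoxy)phenyl]-1-{2-fluoro-4,6-bis(methoxymethoxy)-5-(3-methylbut-2-en-1-yl)-3-[(2S)-5-methyl-2-(prop-1-en-2-yl)hex-4-en-1-yl]phenyl}-2-(methoxymethoxy)-3-(triethylsilyloxy)propan-1-one | C=C(C)[C@@H](CC=C(C)C)Cc1c(OCOC)c(CC=C(C)C)c(OCOC)c(C(=O)[C@H](OCOC)[C@H](O[Si](CC)(CC)CC)c2ccc(OCOC)cc2OCOC)c1F
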